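## Structural features

The target is a biflavanoid in which C4 of an upper 4',7-dihydroxyflavan (resorcinol ring A, pyran ring C, 4-hydroxyphenyl ring B, no oxygen on C3 or C5) is bonded to C8' of a lower (−)-epigallocatechin unit with its phloroglucinol-type ring D, its own pyran ring and a pyrogallol ring. Ring C holds two stereocentres in a 1,3-relationship, C2 (S) and C4 (R), with the two aryl groups trans, whereas the lower unit holds the adjacent cis pair C2' (R) and C3' (R), which is bought with the natural flavan-3-ol. There are eight free hydroxyls, and the pyrogallol ring oxidises in air as soon as it is deprotonated. The benzylic ethers C2–O1 and C2'–O1' open by ionisation in acid or, when the para phenol is free, by quinone methide formation in base, and rings A and D are strong π-nucleophiles. The real difficulty is C4, a doubly benzylic methine between two electron-rich rings, one of them di-ortho-substituted and chiral, which must be joined to C8' and not to C6' with a configuration that cannot be relayed from the lower stereocentres. The second difficulty is the trans relationship, because hydrogen delivered to an sp2 C2 would arrive anti to the C4 aryl group and give cis, so C2 has to be set in the open chain and ring C closed stereospecifically. The key step exploits ring A, in which C4a carries C4, C8a and C7 carry oxygen, and C5, C6 and C8 carry hydrogen: this is the oxidation pattern of the chain C4a–C8a(=O)–C8–C7(=O)–C6–C5(=O)H with C4a–C5 as an aldol bond, a chain that can be stored as a 2-alkyl-4-pyranone with its ring oxygen on C8a.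

## Logic of the disconnections

28 to 27. Seven O–CH2Ph bonds are cut. Carrying every oxygen function except the 7-hydroxyl as one kind of ether lets them all be released in a single neutral step and keeps all earlier intermediates lipophilic and non-oxidisable. The forward step must hydrogenolyse benzyl ethers without touching the cyclic benzylic C–O bonds or the C4–C8' bond.

27 to 26. The O1–C2 bond is cut, which opens ring C to a 1,3-diarylpropanol. Closure by SN2 turns an (R)-carbinol into (2S), so the trans arrangement follows from two centres set independently. The forward step needs clean inversion at a para-alkoxybenzylic carbon; only the ortho phenol can reach C2.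

26 to 25. The O–Si bond is cut. The carbinol oxygen has to be masked while ring A is made, because a free alkoxide could add to the pyranone or to the C8a carbonyl and attach C8a to the wrong oxygen. The group must survive hot hydroxide and leave with fluoride.

25 to 23 through 24. The C4a–C5 bond is cut. Ring A becomes the 3,5-dioxoaldehyde 24, kept as the pyranone 23. The arene and both its oxygens are thereby traded for an acylation product, and no substitution on an aromatic ring is needed. The forward step demands that the aldol through C4a outruns loss of the formyl carbon.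

23 to 18 and 19 through 20, 21 and 22. The C8–C8a bond (acylation) and the ring O–C5 bond (closure with loss of methanol) are cut. Carbons C5 to C8 then come from 19 and the rest is a carboxylic acid. The forward step needs C-acylation of the enolate and an acid closure mild enough for the benzylic silyl ether.

18 to 15 through 16 and 17. The lactone C–O bond is reformed and the O–Si bond cut, a protecting-group interchange. The lactone is the isolable form of the hydroxy acid and a point at which minor stereoisomers can be removed. The forward step must open the lactone and silylate the carboxylate salt without letting the free hydroxy acid close again.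

15 to 13 through 14. The C2–H bond and the lactone C–O bond are cut. The carbinol comes from a catalyst-controlled ketone reduction; C2 is far enough from C4 that reagent control should decide.

13 to 10 and 11 through 12. The C2–C1' bond to ring B is cut. C4 becomes the non-stereogenic centre of a symmetrical anhydride, so its configuration is a choice between two identical arms, made away from the crowded ring D. The forward step needs mono-addition to one of two diastereotopic carbonyls.

10 to 9, then 9 to 6 and 7 through 8. The C3–C4 and C4–C4a bonds are cut. C4 and its two acetic acid arms are assembled from an aldehyde carbon and two molecules of 7, whose acetyl groups are discarded. The forward step must achieve double addition at a hindered aldehyde.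

6 to 4 through 5, then 4 to 3, 2 and 1. The C8'–CHO and C8'–Br bonds and the benzyl ethers are cut. Regiochemistry at C8' is settled by an electrophilic bromination, and the lower stereocentres are bought with 1.

## Other disconnections considered

Alternative 1: The cut is O1–C8a, traced back to a C8a–carbonyl bond. Lactone A1 would arise from indanone A2 by Baeyer–Villiger oxidation with a buffered peracid and migration of the aryl carbon.
- In favour: ring A is bought as an arene, so no aromatisation has to be invented. The oxidation retains configuration at C4, and A1 is a robust intermediate. On precedent for the key step this alternative is the better of the two.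
- Against: the benzyloxy group of A2 is meta to the migrating carbon, so it does not assist migration, and methylene migration to the isomeric lactone competes. The peracid also meets ring D and the trialkoxyphenyl ring.
- Against: A2 needs either an acylation meta to an ether oxygen or conjugate addition of a di-ortho-substituted aryl metal. After A1, ring B must be added to the lactone carbonyl and C2 reduced; hydride then enters anti to the C4 aryl group and gives 2,4-cis.
- Comparison: on structure the chosen plan is better, since it sets C2 by inversion in the open chain. On mechanism the alternative rests on the better known reaction. On step count the two are about equal.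

Alternative 2: The cuts are C3–C4 and O1–C2 together. A chiral phosphoric acid would ionise carbinol A4 to an ortho-quinone methide, which adds styrene A5 to give A3.
- In favour: it is the most convergent plan, closing ring C and setting both stereocentres in one step from pieces a few steps from 6. On step economy it is clearly better than the chosen plan, and it equals it in bringing ring A with its oxygens in place.
- Against: this cycloaddition type is endo-selective and delivers 2,4-cis-diarylchromans, whereas the target is trans.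
- Against: the catalyst would also have to fix the absolute sense at C4 against the chirality and bulk of the di-ortho-substituted aryl group on the methide carbon. Ring D can compete with A5 as the nucleophile.
- Comparison: on structure and mechanism the chosen plan is better, because its stereocentres come from two separate, stereospecific or reagent-controlled events and not from one transition state whose inherent preference is the wrong diastereomer. On step economy the alternative keeps its advantage.

Alternative 3: The cuts are C2–C3 and O1–C2, with hydrogen placed on C4. Hydroformylation of diarylethylene A7 (Rh(acac)(CO)2, chiral ligand, CO/H2) would give the aldehyde, which closes to lactol A6.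
- In favour: it is atom-economical, ring A arrives intact, and the route to A7 is short, so it is better on step count.
- In favour: A6 is at the right oxidation level for adding ring B as an aryl nucleophile to the cyclic oxocarbenium ion. That addition should place the new aryl group axial and so trans to C4, without an SN2 step at an ionisable centre; on this point it is at least the equal of the chosen plan.
- Against: 1,1-diarylethylenes are among the least reactive hydroformylation substrates, and here both rings are ortho-substituted. C4 would be set by hydride delivery to a carbon whose two aryl groups differ little, with hydrogenation as a competing path.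
- Comparison: on the structure of C4 the chosen plan is better, since it selects between two remote arms and its diastereomers are separable. On mechanism the two are level, the key event of each being untested on this substrate class. On step economy the alternative is better.

Key step: step 11

Assumption: one enantiomer of sparteine is taken to steer the aryl group to the carbonyl that leads to 13. The sense of induction is not secured by analogy for a chiral, di-ortho-substituted anhydride; the two possible keto acids are separable diastereomers, and the ligand enantiomer that furnishes 13 is the one used.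

Remark: the descriptors derived from the structures of the route are (R) at the carbinol carbon and (R) at C4 in 23 to 26, and (2S,4R), 2,4-trans, in 27 and 28. The one change of design in the precursor of the key step is that its carbinol is carried as a tert-butyldimethylsilyl ether (23 and 25).

## Route

Step 1
Reactants: 1 (−)-epigallocatechin
Product: 2 5,7,3',4',5'-penta-O-benzyl-(−)-epigallocatechin
Conditions: BnBr (5.5 equiv), K2CO3, DMF, under argon, 0 °C to rt
Reagents that add atoms: benzyl bromide BrCc1ccccc1
Why: Williamson etherification; carbonate deprotonates only the five phenols, so the 3-hydroxyl stays free and C2 never meets a strong base while para phenols are unmasked.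

Step 2
Reactants: 2 5,7,3',4',5'-penta-O-benzyl-(−)-epigallocatechin
Product: 3 3,5,7,3',4',5'-hexa-O-benzyl-(−)-epigallocatechin
Conditions: NaH, BnBr, Bu4NI (cat.), THF/DMF, 0 °C to rt
Reagents that add atoms: benzyl bromide BrCc1ccccc1
Why: Williamson etherification of the secondary alkoxide; with all phenols capped the cis C2/C3 pair has no base-induced epimerisation pathway.

Step 3
Reactants: 3 3,5,7,3',4',5'-hexa-O-benzyl-(−)-epigallocatechin
Product: 4 8-bromo-3,5,7,3',4',5'-hexa-O-benzylepigallocatechin
Conditions: NBS (1.0 equiv), CH2Cl2, −78 to −20 °C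
Reagents that add atoms: N-bromosuccinimide O=C1CCC(=O)N1Br
Why: Electrophilic aromatic bromination; in 5,7-di-O-alkylated flavan-3-ol ethers C8 is attacked in preference to C6 and to the trialkoxyphenyl ring, and one equivalent at low temperature limits dibromination.

Step 4
Reactants: 4 8-bromo-3,5,7,3',4',5'-hexa-O-benzylepigallocatechin
Product: 6 3,5,7,3',4',5'-hexa-O-benzylepigallocatechin-8-carbaldehyde, via aryllithium 5 (not isolated)
Conditions: n-BuLi (1.05 equiv), THF, −78 °C; DMF; aq. NH4Cl
Reagents that add atoms: N,N-dimethylformamide CN(C)C=O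
Why: Bromine–lithium exchange followed by formylation of the aryllithium with DMF; exchange at −78 °C is faster than deprotonation of the benzylic positions.

Step 5
Reactants: 6 3,5,7,3',4',5'-hexa-O-benzylepigallocatechin-8-carbaldehyde; 7 ethyl acetoacetate
Product: 9 3-(hexa-O-benzylepigallocatechin-8-yl)pentanedioic acid, via bis-acetoacetate adduct 8 (not isolated)
Conditions: 7 (2.2 equiv), piperidine (0.2 equiv), EtOH/THF, 50 °C; then KOH (50% aq.), EtOH, reflux; aq. HCl to pH 2
Reagents that add atoms: potassium hydroxide [K+].[OH-]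
Why: Knoevenagel condensation and Michael addition of a second acetoacetate, then double retro-Claisen cleavage and saponification in hot alkali, the classical route to 3-arylglutaric acids. The new carbon C4 is not yet stereogenic because its two arms are identical.

Step 6
Reactants: 9 3-(hexa-O-benzylepigallocatechin-8-yl)pentanedioic acid
Product: 10 3-(hexa-O-benzylepigallocatechin-8-yl)glutaric anhydride
Conditions: Ac2O, 80 °C; evaporate
Reagents that add atoms: none
Why: Cyclodehydration of a 1,5-diacid to the six-membered anhydride by acyl exchange with acetic anhydride.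

Step 7
Reactants: 10 3-(hexa-O-benzylepigallocatechin-8-yl)glutaric anhydride; 11 1-benzyloxy-4-bromobenzene
Product: 13 (3R)-5-(4-benzyloxyphenyl)-5-oxo-3-(hexa-O-benzylepigallocatechin-8-yl)pentanoic acid, via Grignard reagent 12 (not isolated)
Conditions: 11, Mg, THF, rt; then sparteine (1.3 equiv, enantiomer chosen for the (3R) keto acid), PhMe, −78 °C, 10; aq. HCl (1 M)
Reagents that add atoms: none
Why: Sparteine-mediated desymmetrising mono-addition of an aryl Grignard reagent to a 3-substituted glutaric anhydride; the magnesium carboxylate formed protects the ketone from a second addition. The choice between the two diastereotopic carbonyls sets C4 as (R), and the minor keto acid is a separable diastereomer.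

Step 8
Reactants: 13 (3R)-5-(4-benzyloxyphenyl)-5-oxo-3-(hexa-O-benzylepigallocatechin-8-yl)pentanoic acid
Product: 15 (4R,6R)-6-(4-benzyloxyphenyl)-4-(hexa-O-benzylepigallocatechin-8-yl)tetrahydropyran-2-one, via hydroxy acid 14 (not isolated)
Conditions: RuCl[(R,R)-TsDPEN](p-cymene) (2 mol%), HCO2H/Et3N (5:2), DMF, 40 °C; then PhMe, 60 °C
Reagents that add atoms: none
Why: Noyori asymmetric transfer hydrogenation; the (R,R)-catalyst should give the (R)-carbinol as it does for aryl alkyl ketones, the centre being too far from C4 for substrate bias. The δ-hydroxy acid lactonises on warming to the cis-4,6-diaryl lactone, where stereoisomers from steps 7 and 8 can be removed.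

Step 9
Reactants: 15 (4R,6R)-6-(4-benzyloxyphenyl)-4-(hexa-O-benzylepigallocatechin-8-yl)tetrahydropyran-2-one
Product: 18 (3R,5R)-5-(4-benzyloxyphenyl)-5-(tert-butyldimethylsilyloxy)-3-(hexa-O-benzylepigallocatechin-8-yl)pentanoic acid, via potassium carboxylate 16 (not isolated), via bis-silyl derivative 17 (not isolated)
Conditions: KOH (1.1 equiv), THF/MeOH/H2O, rt; evaporate, azeotrope with PhMe; TBSCl (2.5 equiv), imidazole, DMF, rt; then K2CO3, MeOH/THF/H2O, rt; citric acid to pH 5
Reagents that add atoms: tert-butyldimethylsilyl chloride CC(C)(C)[Si](C)(C)Cl; potassium hydroxide [K+].[OH-]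
Why: Saponification of the lactone gives the potassium δ-hydroxy carboxylate, which is silylated as the salt so that the free hydroxy acid never forms and cannot close back to the lactone. Exhaustive silylation and selective cleavage of the silyl ester then leave the carbinol as a base-stable silyl ether and free the carboxyl group without strong acid.

Step 10
Reactants: 18 (3R,5R)-5-(4-benzyloxyphenyl)-5-(tert-butyldimethylsilyloxy)-3-(hexa-O-benzylepigallocatechin-8-yl)pentanoic acid; 19 (E)-4-methoxybut-3-en-2-one
Product: 23 2-[(2R,4R)-4-(4-benzyloxyphenyl)-4-(tert-butyldimethylsilyloxy)-2-(hexa-O-benzylepigallocatechin-8-yl)butyl]-4H-pyran-4-one, via acid chloride 20 (not isolated), via lithium enolate 21 (not isolated), via methoxy enedione 22 (not isolated)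
Conditions: 18, 1-chloro-N,N,2-trimethylprop-1-en-1-amine, CH2Cl2, 0 °C; 19 (2.5 equiv), LiN(SiMe3)2 (2.5 equiv), THF, −78 °C, then 20; aq. NH4Cl; then CF3CO2H (0.2 equiv), PhMe, rt
Reagents that add atoms: none
Why: Neutral acid chloride formation, C-acylation of the lithium enolate of 19 (the second equivalent deprotonates the β-diketone), then acid-catalysed addition–elimination of the enol oxygen with loss of methanol to close the 4-pyranone. Only a catalytic amount of acid in toluene is used because the benzylic silyl ether is ionisable.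

Step 11
Reactants: 23 2-[(2R,4R)-4-(4-benzyloxyphenyl)-4-(tert-butyldimethylsilyloxy)-2-(hexa-O-benzylepigallocatechin-8-yl)butyl]-4H-pyran-4-one
Product: 25 4-[(1R,3R)-3-(4-benzyloxyphenyl)-3-(tert-butyldimethylsilyloxy)-1-(hexa-O-benzylepigallocatechin-8-yl)propyl]benzene-1,3-diol, via dioxoaldehyde 24 (not isolated)
Conditions: KOH (1 M aq., 10 equiv), 1,4-dioxane, degassed, under argon, 70 °C; then aq. NH4Cl
Reagents that add atoms: none
Why: Proposed new method: hydroxide adds to the one unsubstituted α-carbon of the pyranone, the ring opens by C–O cleavage to the enolate of 24, and the C4a methylene, the only enolisable carbon that can reach the formyl carbon through a six-membered transition state, adds to the aldehyde carbon. This closes ring A by a 6-(enolendo)-exo-trig aldol, every other intramolecular aldol of the chain being four-membered; loss of water and two enolisations give the resorcinol, and this irreversible aromatisation is what should draw material out of the pyranone/open-chain equilibrium. The closest known reaction type is the base-induced conversion of 2,6-dimethyl-4-pyranone and of 3,5,7-tricarbonyl chains into orcinol-type resorcinols, where the acceptor is a ketone; an aldehyde acceptor from a 6-unsubstituted 2-alkylpyranone has not been shown. No stereocentre is formed: C4 is β to the C8a carbonyl and has no leaving group or acidic hydrogen, and C2 is held as a silyl ether. The selectivity needed is aldol over hydroxide-induced loss of the formyl carbon from the β-ketoaldehyde, and the higher electrophilicity of the aldehyde and the intramolecular six-ring closure are what should favour the aldol. The silyl ether stops the C2 oxygen from adding to the pyranone or to the C8a carbonyl, which in the free alcohol could bind C8a to the carbinol oxygen and close ring C with retention to the wrong C2 epimer.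

Step 12
Reactants: 25 4-[(1R,3R)-3-(4-benzyloxyphenyl)-3-(tert-butyldimethylsilyloxy)-1-(hexa-O-benzylepigallocatechin-8-yl)propyl]benzene-1,3-diol
Product: 26 4-[(1R,3R)-3-(4-benzyloxyphenyl)-3-hydroxy-1-(hexa-O-benzylepigallocatechin-8-yl)propyl]benzene-1,3-diol
Conditions: Bu4NF, AcOH, THF, under argon, 0 °C to rt
Reagents that add atoms: none
Why: Fluoride cleavage of the silyl ether; acetic acid buffering keeps the resorcinol from sitting as an air-sensitive phenolate.

Step 13
Reactants: 26 4-[(1R,3R)-3-(4-benzyloxyphenyl)-3-hydroxy-1-(hexa-O-benzylepigallocatechin-8-yl)propyl]benzene-1,3-diol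
Product: 27 (2S,4R)-2-(4-benzyloxyphenyl)-4-(hexa-O-benzylepigallocatechin-8-yl)chroman-7-ol
Conditions: PPh3, DIAD, PhMe/THF, 0.01 M, −20 to 0 °C
Reagents that add atoms: none
Why: Intramolecular Mitsunobu etherification: the oxyphosphonium of the (R)-carbinol is displaced by the ortho phenol in a 6-exo-tet SN2 step with inversion, which should give (2S) and the 2,4-trans chroman. The para phenol cannot reach C2, and cold, dilute, weakly polar conditions are chosen to keep the para-alkoxybenzylic centre from ionising.

Step 14
Reactants: 27 (2S,4R)-2-(4-benzyloxyphenyl)-4-(hexa-O-benzylepigallocatechin-8-yl)chroman-7-ol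
Product: 28 (2S,4R)-2-(4-hydroxyphenyl)-4-[(−)-epigallocatechin-8-yl]chroman-7-ol (CNP0220331.1)
Conditions: H2 (1 atm), Pd(OH)2/C, THF/MeOH, rt; filter under argon
Reagents that add atoms: none
Why: Hydrogenolysis of seven benzyl ethers; benzyl aryl and benzyl alkyl ethers should cleave faster than the cyclic benzylic C–O bonds, as in the deprotection of benzylated flavan-3-ol oligomers.

## Compound list

1 | (−)-epigallocatechin, (2R,3R) | Oc1cc(O)c2c(c1)O[C@H](c1cc(O)c(O)c(O)c1)[C@H](O)C2 | starting material
2 | 5,7,3',4',5'-penta-O-benzyl-(−)-epigallocatechin | O(Cc1ccccc1)c1cc(OCc2ccccc2)c2c(c1)O[C@H](c1cc(OCc3ccccc3)c(OCc3ccccc3)c(OCc3ccccc3)c1)[C@H](O)C2 | intermediate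
3 | 3,5,7,3',4',5'-hexa-O-benzyl-(−)-epigallocatechin | O(Cc1ccccc1)c1cc(OCc2ccccc2)c2c(c1)O[C@H](c1cc(OCc3ccccc3)c(OCc3ccccc3)c(OCc3ccccc3)c1)[C@H](OCc1ccccc1)C2 | intermediate
4 | 8-bromo-hexa-O-benzylepigallocatechin | Brc5c(OCc6ccccc6)cc(OCc6ccccc6)c6c5O[C@H](c5cc(OCc7ccccc7)c(OCc7ccccc7)c(OCc7ccccc7)c5)[C@H](OCc5ccccc5)C6 | intermediate
5 | 8-lithio-hexa-O-benzylepigallocatechin | [Li]c5c(OCc6ccccc6)cc(OCc6ccccc6)c6c5O[C@H](c5cc(OCc7ccccc7)c(OCc7ccccc7)c(OCc7ccccc7)c5)[C@H](OCc5ccccc5)C6 | intermediate
6 | hexa-O-benzylepigallocatechin-8-carbaldehyde | O=Cc5c(OCc6ccccc6)cc(OCc6ccccc6)c6c5O[C@H](c5cc(OCc7ccccc7)c(OCc7ccccc7)c(OCc7ccccc7)c5)[C@H](OCc5ccccc5)C6 | intermediate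
7 | ethyl acetoacetate | CCOC(=O)CC(C)=O | starting material
8 | diethyl 2,4-diacetyl-3-(hexa-O-benzylepigallocatechin-8-yl)pentanedioate (mixture of isomers, may sit as its cyclic aldol) | CCOC(=O)C(C(C)=O)C(c5c(OCc6ccccc6)cc(OCc6ccccc6)c6c5O[C@H](c5cc(OCc7ccccc7)c(OCc7ccccc7)c(OCc7ccccc7)c5)[C@H](OCc5ccccc5)C6)C(C(C)=O)C(=O)OCC | intermediate
9 | 3-(hexa-O-benzylepigallocatechin-8-yl)pentanedioic acid | OC(=O)CC(c5c(OCc6ccccc6)cc(OCc6ccccc6)c6c5O[C@H](c5cc(OCc7ccccc7)c(OCc7ccccc7)c(OCc7ccccc7)c5)[C@H](OCc5ccccc5)C6)CC(=O)O | intermediate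
10 | 3-(hexa-O-benzylepigallocatechin-8-yl)glutaric anhydride | O=C1CC(c5c(OCc6ccccc6)cc(OCc6ccccc6)c6c5O[C@H](c5cc(OCc7ccccc7)c(OCc7ccccc7)c(OCc7ccccc7)c5)[C@H](OCc5ccccc5)C6)CC(=O)O1 | intermediate
11 | 1-benzyloxy-4-bromobenzene | Brc1ccc(OCc2ccccc2)cc1 | starting material
12 | 4-benzyloxyphenylmagnesium bromide | Br[Mg]c1ccc(OCc2ccccc2)cc1 | intermediate
13 | (3R)-5-(4-benzyloxyphenyl)-5-oxo-3-(hexa-O-benzylepigallocatechin-8-yl)pentanoic acid | OC(=O)C[C@H](c5c(OCc6ccccc6)cc(OCc6ccccc6)c6c5O[C@H](c5cc(OCc7ccccc7)c(OCc7ccccc7)c(OCc7ccccc7)c5)[C@H](OCc5ccccc5)C6)CC(=O)c1ccc(OCc2ccccc2)cc1 | intermediate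
14 | (3R,5R)-5-(4-benzyloxyphenyl)-5-hydroxy-3-(hexa-O-benzylepigallocatechin-8-yl)pentanoic acid | OC(=O)C[C@H](c5c(OCc6ccccc6)cc(OCc6ccccc6)c6c5O[C@H](c5cc(OCc7ccccc7)c(OCc7ccccc7)c(OCc7ccccc7)c5)[C@H](OCc5ccccc5)C6)C[C@@H](O)c1ccc(OCc2ccccc2)cc1 | intermediate
15 | (4R,6R)-6-(4-benzyloxyphenyl)-4-(hexa-O-benzylepigallocatechin-8-yl)tetrahydropyran-2-one (cis) | O=C1C[C@H](c5c(OCc6ccccc6)cc(OCc6ccccc6)c6c5O[C@H](c5cc(OCc7ccccc7)c(OCc7ccccc7)c(OCc7ccccc7)c5)[C@H](OCc5ccccc5)C6)C[C@@H](O1)c1ccc(OCc2ccccc2)cc1 | intermediate
16 | potassium (3R,5R)-5-(4-benzyloxyphenyl)-5-hydroxy-3-(hexa-O-benzylepigallocatechin-8-yl)pentanoate | [K+].[O-]C(=O)C[C@H](c5c(OCc6ccccc6)cc(OCc6ccccc6)c6c5O[C@H](c5cc(OCc7ccccc7)c(OCc7ccccc7)c(OCc7ccccc7)c5)[C@H](OCc5ccccc5)C6)C[C@@H](O)c1ccc(OCc2ccccc2)cc1 | intermediate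
17 | tert-butyldimethylsilyl (3R,5R)-5-(4-benzyloxyphenyl)-5-(tert-butyldimethylsilyloxy)-3-(hexa-O-benzylepigallocatechin-8-yl)pentanoate | CC(C)(C)[Si](C)(C)OC(=O)C[C@H](c5c(OCc6ccccc6)cc(OCc6ccccc6)c6c5O[C@H](c5cc(OCc7ccccc7)c(OCc7ccccc7)c(OCc7ccccc7)c5)[C@H](OCc5ccccc5)C6)C[C@@H](O[Si](C)(C)C(C)(C)C)c1ccc(OCc2ccccc2)cc1 | intermediate
18 | (3R,5R)-5-(4-benzyloxyphenyl)-5-(tert-butyldimethylsilyloxy)-3-(hexa-O-benzylepigallocatechin-8-yl)pentanoic acid | OC(=O)C[C@H](c5c(OCc6ccccc6)cc(OCc6ccccc6)c6c5O[C@H](c5cc(OCc7ccccc7)c(OCc7ccccc7)c(OCc7ccccc7)c5)[C@H](OCc5ccccc5)C6)C[C@@H](O[Si](C)(C)C(C)(C)C)c1ccc(OCc2ccccc2)cc1 | intermediate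
19 | (E)-4-methoxybut-3-en-2-one | CO/C=C/C(C)=O | starting material
20 | (3R,5R)-5-(4-benzyloxyphenyl)-5-(tert-butyldimethylsilyloxy)-3-(hexa-O-benzylepigallocatechin-8-yl)pentanoyl chloride | ClC(=O)C[C@H](c5c(OCc6ccccc6)cc(OCc6ccccc6)c6c5O[C@H](c5cc(OCc7ccccc7)c(OCc7ccccc7)c(OCc7ccccc7)c5)[C@H](OCc5ccccc5)C6)C[C@@H](O[Si](C)(C)C(C)(C)C)c1ccc(OCc2ccccc2)cc1 | intermediate
21 | lithium (E)-4-methoxybuta-1,3-dien-2-olate | [Li]OC(=C)/C=C/OC | intermediate
22 | (1E,7R,9R)-9-(4-benzyloxyphenyl)-9-(tert-butyldimethylsilyloxy)-7-(hexa-O-benzylepigallocatechin-8-yl)-1-methoxynon-1-ene-3,5-dione | CO/C=C/C(=O)CC(=O)C[C@H](c5c(OCc6ccccc6)cc(OCc6ccccc6)c6c5O[C@H](c5cc(OCc7ccccc7)c(OCc7ccccc7)c(OCc7ccccc7)c5)[C@H](OCc5ccccc5)C6)C[C@@H](O[Si](C)(C)C(C)(C)C)c1ccc(OCc2ccccc2)cc1 | intermediate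
23 | 2-[(2R,4R)-4-(4-benzyloxyphenyl)-4-(tert-butyldimethylsilyloxy)-2-(hexa-O-benzylepigallocatechin-8-yl)butyl]-4H-pyran-4-one | O=c1ccoc(C[C@H](c5c(OCc6ccccc6)cc(OCc6ccccc6)c6c5O[C@H](c5cc(OCc7ccccc7)c(OCc7ccccc7)c(OCc7ccccc7)c5)[C@H](OCc5ccccc5)C6)C[C@@H](O[Si](C)(C)C(C)(C)C)c2ccc(OCc3ccccc3)cc2)c1 | intermediate
24 | (7R,9R)-9-(4-benzyloxyphenyl)-9-(tert-butyldimethylsilyloxy)-7-(hexa-O-benzylepigallocatechin-8-yl)-3,5-dioxononanal | O=CCC(=O)CC(=O)C[C@H](c5c(OCc6ccccc6)cc(OCc6ccccc6)c6c5O[C@H](c5cc(OCc7ccccc7)c(OCc7ccccc7)c(OCc7ccccc7)c5)[C@H](OCc5ccccc5)C6)C[C@@H](O[Si](C)(C)C(C)(C)C)c1ccc(OCc2ccccc2)cc1 | intermediate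
25 | 4-[(1R,3R)-3-(4-benzyloxyphenyl)-3-(tert-butyldimethylsilyloxy)-1-(hexa-O-benzylepigallocatechin-8-yl)propyl]benzene-1,3-diol | Oc1ccc([C@H](c5c(OCc6ccccc6)cc(OCc6ccccc6)c6c5O[C@H](c5cc(OCc7ccccc7)c(OCc7ccccc7)c(OCc7ccccc7)c5)[C@H](OCc5ccccc5)C6)C[C@@H](O[Si](C)(C)C(C)(C)C)c2ccc(OCc3ccccc3)cc2)c(O)c1 | intermediate
26 | 4-[(1R,3R)-3-(4-benzyloxyphenyl)-3-hydroxy-1-(hexa-O-benzylepigallocatechin-8-yl)propyl]benzene-1,3-diol | Oc1ccc([C@H](c5c(OCc6ccccc6)cc(OCc6ccccc6)c6c5O[C@H](c5cc(OCc7ccccc7)c(OCc7ccccc7)c(OCc7ccccc7)c5)[C@H](OCc5ccccc5)C6)C[C@@H](O)c2ccc(OCc3ccccc3)cc2)c(O)c1 | intermediate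
27 | (2S,4R)-2-(4-benzyloxyphenyl)-4-(hexa-O-benzylepigallocatechin-8-yl)chroman-7-ol (2,4-trans) | O(Cc1ccccc1)c1ccc([C@@H]2C[C@@H](c5c(OCc6ccccc6)cc(OCc6ccccc6)c6c5O[C@H](c5cc(OCc7ccccc7)c(OCc7ccccc7)c(OCc7ccccc7)c5)[C@H](OCc5ccccc5)C6)c3ccc(O)cc3O2)cc1 | intermediate
28 | (2S,4R)-2-(4-hydroxyphenyl)-4-[(2R,3R)-epigallocatechin-8-yl]chroman-7-ol (CNP0220331.1) | Oc1ccc([C@@H]2C[C@@H](c3c(O)cc(O)c4c3O[C@H](c3cc(O)c(O)c(O)c3)[C@H](O)C4)c3ccc(O)cc3O2)cc1 | target

## Step count and least certain steps

Total step count: 14. Longest linear sequence: 14 steps, from 1 to 28; 7, 11 and 19 are used as bought.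

**Step 11 (key step).** The most likely failure is hydroxide-induced loss of the formyl carbon as formate from the opened β-ketoaldehyde before the C4a aldol can take place, because the chain sits mainly as enolates at C6 and C8 and the C4a enolate is the least populated. Return to the pyranone on neutralisation and air oxidation of the resorcinolate are lesser risks.
Fallback, by known chemistry, setting out from 18 and coming back at 25: 18 is esterified with Me3SiCHN2 in PhMe/MeOH to the methyl ester F1. The lithium enolate of F1 (LiN(iPr)2, THF, −78 °C), which can form only at C4a, is added to but-3-en-2-one in a Michael reaction, and KOtBu then drives the Claisen closure of the methyl ketone onto the ester to give the 4-substituted cyclohexane-1,3-dione F2. F2 is aromatised to 25 by aerobic dehydrogenation with divalent palladium (Pd(O2CCF3)2, O2, DMSO). This builds the same C4a–C5 bond by conjugate addition and reaches the resorcinol by oxidation instead of by aldol dehydration.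

**Step 7.** Selection between the two diastereotopic carbonyls may be poor, because the seven ether oxygens can bind magnesium in competition with sparteine and the substrate's own chirality may oppose the ligand. A second Grignard addition to the ketone is a lesser risk.
Fallback, setting out from 10 and coming back at 13: alkaloid-mediated methanolysis (quinidine or quinine, PhMe, −50 °C) gives the hemiester F3, whose diastereomers can be separated. (COCl)2 converts it into the acid chloride F4, CuI-catalysed acylation of 12 at −78 °C gives the keto ester F5, and LiOH hydrolysis returns 13. The desymmetrisation is thereby moved from the carbon nucleophile to a small oxygen nucleophile.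

**Step 5.** The second acetoacetate may fail to add to the crowded, electron-rich arylidene, and retro-Michael loss of one arm may occur in hot alkali.
Fallback, setting out from 6 and coming back at 9: condensation with 2,2-dimethyl-1,3-dioxane-4,6-dione gives the far more electrophilic arylidene F6, to which sodium dimethyl malonate adds to give the adduct F7. Saponification (aq. NaOH, THF), acidification and double decarboxylation in pyridine/water at 90 °C give 9.

**Step 13.** The oxyphosphonium may ionise to the para-alkoxybenzylic cation before the phenol displaces it, with loss of configuration at C2; intermolecular alkylation of the 7-hydroxyl is a lesser risk.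
Fallback, setting out from 26 and coming back at 27: stereospecific displacement is abandoned in favour of an acid-catalysed, equilibrating cyclodehydration (camphorsulfonic acid, catalytic, CH2Cl2). The C2–O1 bond of the product re-ionises under these conditions. The di-ortho-substituted aryl group on C4 should prefer the quasi-axial position to avoid the hydrogen on C5, and with the C2 aryl group equatorial this would favour the trans chroman 27. The separable cis epimer F8 is returned to the same conditions. The position of this equilibrium is an expectation and would have to be established.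

## Further compounds

F1 | step 11 | methyl (3R,5R)-5-(4-benzyloxyphenyl)-5-(tert-butyldimethylsilyloxy)-3-(hexa-O-benzylepigallocatechin-8-yl)pentanoate | COC(=O)C[C@H](c5c(OCc6ccccc6)cc(OCc6ccccc6)c6c5O[C@H](c5cc(OCc7ccccc7)c(OCc7ccccc7)c(OCc7ccccc7)c5)[C@H](OCc5ccccc5)C6)C[C@@H](O[Si](C)(C)C(C)(C)C)c1ccc(OCc2ccccc2)cc1
F2 | step 11 | 4-[(1R,3R)-3-(4-benzyloxyphenyl)-3-(tert-butyldimethylsilyloxy)-1-(hexa-O-benzylepigallocatechin-8-yl)propyl]cyclohexane-1,3-dione | O=C1CCC([C@H](c5c(OCc6ccccc6)cc(OCc6ccccc6)c6c5O[C@H](c5cc(OCc7ccccc7)c(OCc7ccccc7)c(OCc7ccccc7)c5)[C@H](OCc5ccccc5)C6)C[C@@H](O[Si](C)(C)C(C)(C)C)c2ccc(OCc3ccccc3)cc2)C(=O)C1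
F3 | step 7 | (3R)-5-methoxy-5-oxo-3-(hexa-O-benzylepigallocatechin-8-yl)pentanoic acid | COC(=O)C[C@H](c5c(OCc6ccccc6)cc(OCc6ccccc6)c6c5O[C@H](c5cc(OCc7ccccc7)c(OCc7ccccc7)c(OCc7ccccc7)c5)[C@H](OCc5ccccc5)C6)CC(=O)O
F4 | step 7 | methyl (3S)-5-chloro-5-oxo-3-(hexa-O-benzylepigallocatechin-8-yl)pentanoate | COC(=O)C[C@H](c5c(OCc6ccccc6)cc(OCc6ccccc6)c6c5O[C@H](c5cc(OCc7ccccc7)c(OCc7ccccc7)c(OCc7ccccc7)c5)[C@H](OCc5ccccc5)C6)CC(=O)Cl
F5 | step 7 | methyl (3R)-5-(4-benzyloxyphenyl)-5-oxo-3-(hexa-O-benzylepigallocatechin-8-yl)pentanoate | COC(=O)C[C@H](c5c(OCc6ccccc6)cc(OCc6ccccc6)c6c5O[C@H](c5cc(OCc7ccccc7)c(OCc7ccccc7)c(OCc7ccccc7)c5)[C@H](OCc5ccccc5)C6)CC(=O)c1ccc(OCc2ccccc2)cc1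
F6 | step 5 | 5-[(hexa-O-benzylepigallocatechin-8-yl)methylidene]-2,2-dimethyl-1,3-dioxane-4,6-dione | CC1(C)OC(=O)C(=Cc5c(OCc6ccccc6)cc(OCc6ccccc6)c6c5O[C@H](c5cc(OCc7ccccc7)c(OCc7ccccc7)c(OCc7ccccc7)c5)[C@H](OCc5ccccc5)C6)C(=O)O1
F7 | step 5 | dimethyl 2-[(2,2-dimethyl-4,6-dioxo-1,3-dioxan-5-yl)(hexa-O-benzylepigallocatechin-8-yl)methyl]malonate | COC(=O)C(C(=O)OC)C(c5c(OCc6ccccc6)cc(OCc6ccccc6)c6c5O[C@H](c5cc(OCc7ccccc7)c(OCc7ccccc7)c(OCc7ccccc7)c5)[C@H](OCc5ccccc5)C6)C1C(=O)OC(C)(C)OC1=O
F8 | step 13 | (2R,4R)-2-(4-benzyloxyphenyl)-4-(hexa-O-benzylepigallocatechin-8-yl)chroman-7-ol (2,4-cis) | O(Cc1ccccc1)c1ccc([C@H]2C[C@@H](c5c(OCc6ccccc6)cc(OCc6ccccc6)c6c5O[C@H](c5cc(OCc7ccccc7)c(OCc7ccccc7)c(OCc7ccccc7)c5)[C@H](OCc5ccccc5)C6)c3ccc(O)cc3O2)cc1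
A1 | alternative 1 | (4R)-7-benzyloxy-4-(hexa-O-benzylepigallocatechin-8-yl)chroman-2-one | O=C1C[C@@H](c5c(OCc6ccccc6)cc(OCc6ccccc6)c6c5O[C@H](c5cc(OCc7ccccc7)c(OCc7ccccc7)c(OCc7ccccc7)c5)[C@H](OCc5ccccc5)C6)c2ccc(OCc3ccccc3)cc2O1
A2 | alternative 1 | (3R)-6-benzyloxy-3-(hexa-O-benzylepigallocatechin-8-yl)indan-1-one | O=C1C[C@@H](c5c(OCc6ccccc6)cc(OCc6ccccc6)c6c5O[C@H](c5cc(OCc7ccccc7)c(OCc7ccccc7)c(OCc7ccccc7)c5)[C@H](OCc5ccccc5)C6)c2ccc(OCc3ccccc3)cc21
A3 | alternative 2 | (2S,4R)-7-benzyloxy-2-(4-benzyloxyphenyl)-4-(hexa-O-benzylepigallocatechin-8-yl)chroman (octa-O-benzyl target) | O(Cc1ccccc1)c1ccc([C@@H]2C[C@@H](c5c(OCc6ccccc6)cc(OCc6ccccc6)c6c5O[C@H](c5cc(OCc7ccccc7)c(OCc7ccccc7)c(OCc7ccccc7)c5)[C@H](OCc5ccccc5)C6)c3ccc(OCc4ccccc4)cc3O2)cc1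
A4 | alternative 2 | (4-benzyloxy-2-hydroxyphenyl)(hexa-O-benzylepigallocatechin-8-yl)methanol | OC(c5c(OCc6ccccc6)cc(OCc6ccccc6)c6c5O[C@H](c5cc(OCc7ccccc7)c(OCc7ccccc7)c(OCc7ccccc7)c5)[C@H](OCc5ccccc5)C6)c1ccc(OCc2ccccc2)cc1O
A5 | alternative 2 | 4-benzyloxystyrene | C=Cc1ccc(OCc2ccccc2)cc1
A6 | alternative 3 | (4R)-7-benzyloxy-4-(hexa-O-benzylepigallocatechin-8-yl)chroman-2-ol (anomers) | OC1C[C@@H](c5c(OCc6ccccc6)cc(OCc6ccccc6)c6c5O[C@H](c5cc(OCc7ccccc7)c(OCc7ccccc7)c(OCc7ccccc7)c5)[C@H](OCc5ccccc5)C6)c2ccc(OCc3ccccc3)cc2O1
A7 | alternative 3 | 5-benzyloxy-2-[1-(hexa-O-benzylepigallocatechin-8-yl)ethenyl]phenol | C=C(c5c(OCc6ccccc6)cc(OCc6ccccc6)c6c5O[C@H](c5cc(OCc7ccccc7)c(OCc7ccccc7)c(OCc7ccccc7)c5)[C@H](OCc5ccccc5)C6)c1ccc(OCc2ccccc2)cc1O
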